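**Retrosynthetic overview**
- The strategy rests on the ester bond between the carboxyl carbon C1 of ring A (the orsellinate ring, where C1 sits between C2–OH and C6–CH3) and the carbinol oxygen of the first (R)-3-hydroxybutanoate (unit B). This bond is made on an open-chain acylketene, before ring A exists.
- Last disconnection: hydrogenolysis of the four benzyl ethers on rings C and E. Before it, ring A is built in one operation from a diketo-dioxinone and the tetra-O-benzyl chain alcohol B–C–D–E (ketene capture, then C2–C7 aldol closure and aromatisation).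
- Chain alcohol: the B–C and D–E ester bonds come from carbodiimide couplings. The hindered ring C benzoate (C–D bond) comes from a Mitsunobu inversion of (S)-pent-4-en-2-ol, whose alkene is then cleaved to the butanoate carboxyl.
- Ring C acid and ring E alcohol both derive from one arylpropanol (aryl Grignard + (R)-propylene oxide). The ring C carboxyl is introduced by bromination, Br/Li exchange and CO2. The diketo-dioxinone comes from two enolate acylations of 2,2,6-trimethyl-1,3-dioxin-4-one.
- Ring order: rings C and E are bought as 5-bromoresorcinol; ring A is the only ring formed, in step 17.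

Key step: step 17

Remark: units are lettered from the acyl terminus (ring A orsellinate, B 3-oxybutanoate, ring C resorcylate, D 3-oxybutanoate, ring E resorcinol). All four carbinol centres are read as (R). (S)-Pent-4-en-2-ol, (R)-propylene oxide and methyl (R)-3-hydroxybutanoate are assumed to be bought in high enantiomeric purity.

**Route**

Step 1
Reactants: 1 5-bromoresorcinol
Product: 2 1,3-bis(benzyloxy)-5-bromobenzene
Conditions: BnBr (2.3 equiv), K2CO3, DMF, rt → 50 °C
Reagents that add atoms: benzyl bromide, BrCc1ccccc1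
Why: Williamson etherification: the two phenoxides are the only nucleophiles present and the aryl bromide does not react with carbonate or benzyl bromide, so the bis-benzyl ether should form cleanly.

Step 2
Reactants: 2 1,3-bis(benzyloxy)-5-bromobenzene; 3 (R)-propylene oxide
Product: 5 (R)-1-[3,5-bis(benzyloxy)phenyl]propan-2-ol, via arylmagnesium bromide 4 (not isolated)
Conditions: Mg, cat. I2, THF, reflux; then CuI (10 mol %), 3, −30 → 0 °C; aq. NH4Cl
Reagents that add atoms: none
Why: Copper-catalysed Grignard opening of a terminal epoxide: the aryl group should attack the unsubstituted CH2 of 3, so the C–O stereocentre is not involved and keeps its (R) configuration in the 1-aryl-2-propanol.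

Step 3
Reactants: 5 (R)-1-[3,5-bis(benzyloxy)phenyl]propan-2-ol
Product: 6 (R)-{[1-(3,5-bis(benzyloxy)phenyl)propan-2-yl]oxy}(tert-butyl)dimethylsilane
Conditions: TBSCl, imidazole, DMF, rt
Reagents that add atoms: tert-butyldimethylsilyl chloride, CC(C)(C)[Si](C)(C)Cl
Why: Silylation of a secondary alcohol (TBSCl/imidazole) gives an ether that withstands the organolithium, Mitsunobu, ozonolysis and Pinnick steps and is orthogonal to the benzyl ethers.

Step 4
Reactants: 6 (R)-{[1-(3,5-bis(benzyloxy)phenyl)propan-2-yl]oxy}(tert-butyl)dimethylsilane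
Product: 7 (R)-{[1-(3,5-bis(benzyloxy)-2-bromophenyl)propan-2-yl]oxy}(tert-butyl)dimethylsilane
Conditions: NBS (1.0 equiv), MeCN, 0 °C, dark
Reagents that add atoms: N-bromosuccinimide, O=C1CCC(=O)N1Br
Why: Electrophilic aromatic bromination with NBS should take place at ring position 2 (ortho to the side chain, para to one benzyloxy group), the usual site for 5-alkylresorcinol diethers, rather than at position 4 between the two benzyloxy groups, and one equivalent at 0 °C limits dibromination.

Step 5
Reactants: 7 (R)-{[1-(3,5-bis(benzyloxy)-2-bromophenyl)propan-2-yl]oxy}(tert-butyl)dimethylsilane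
Product: 9 2,4-bis(benzyloxy)-6-[(R)-2-(tert-butyldimethylsilyloxy)propyl]benzoic acid, via aryllithium 8 (not isolated)
Conditions: n-BuLi (1.1 equiv), THF, −78 °C, 10 min; CO2 (g), −78 → 0 °C; 1 M HCl to pH 4, 0 °C
Reagents that add atoms: carbon dioxide, O=C=O
Why: Bromine–lithium exchange and carboxylation of the aryllithium put the carboxyl carbon exactly where bromine was, and at −78 °C the exchange should outrun deprotonation of the benzyl ethers and migration of silicon from oxygen to the aryl carbanion.

Step 6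
Reactants: 9 2,4-bis(benzyloxy)-6-[(R)-2-(tert-butyldimethylsilyloxy)propyl]benzoic acid; 10 (S)-pent-4-en-2-ol
Product: 11 (R)-pent-4-en-2-yl 2,4-bis(benzyloxy)-6-[(R)-2-(tert-butyldimethylsilyloxy)propyl]benzoate
Conditions: PPh3, DIAD, THF, 0 °C → rt
Reagents that add atoms: none
Why: Mitsunobu esterification makes the crowded 2,6-disubstituted carboxylate the nucleophile, so hindrance at its carbonyl carbon is irrelevant, and SN2 displacement at the activated carbinol inverts (S)-10 to the (R)-configured carbinol carbon of unit D.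

Step 7
Reactants: 11 (R)-pent-4-en-2-yl 2,4-bis(benzyloxy)-6-[(R)-2-(tert-butyldimethylsilyloxy)propyl]benzoate
Product: 13 (R)-4-oxobutan-2-yl 2,4-bis(benzyloxy)-6-[(R)-2-(tert-butyldimethylsilyloxy)propyl]benzoate, via ozonide 12 (not isolated)
Conditions: O3, CH2Cl2, −78 °C (Sudan III end point); then PPh3, −78 °C → rt
Reagents that add atoms: ozone, [O-][O+]=O
Why: Ozonolysis with reductive work-up cleaves the terminal alkene, which consumes ozone far faster than the ester-deactivated arene or the benzyl ethers when addition is stopped at the indicator end point, and the neutral phosphine reduction avoids β-elimination of the aroate from the aldehyde.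

Step 8
Reactants: 13 (R)-4-oxobutan-2-yl 2,4-bis(benzyloxy)-6-[(R)-2-(tert-butyldimethylsilyloxy)propyl]benzoate
Product: 14 (R)-3-({2,4-bis(benzyloxy)-6-[(R)-2-(tert-butyldimethylsilyloxy)propyl]benzoyl}oxy)butanoic acid
Conditions: NaClO2, NaH2PO4, 2-methyl-2-butene, t-BuOH/H2O, 0 °C → rt
Reagents that add atoms: sodium chlorite, [Na+].[O-]Cl=O
Why: Pinnick oxidation at pH 3–4 takes the aldehyde to the acid without base, so the β-aroyloxy group stays in place, and the alkene scavenger removes HOCl before it can chlorinate the electron-rich rings.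

Step 9
Reactants: 14 (R)-3-({2,4-bis(benzyloxy)-6-[(R)-2-(tert-butyldimethylsilyloxy)propyl]benzoyl}oxy)butanoic acid; 5 (R)-1-[3,5-bis(benzyloxy)phenyl]propan-2-ol
Product: 15 (R)-1-[3,5-bis(benzyloxy)phenyl]propan-2-yl (R)-3-({2,4-bis(benzyloxy)-6-[(R)-2-(tert-butyldimethylsilyloxy)propyl]benzoyl}oxy)butanoate (TBS-protected C–D–E diester)
Conditions: EDC·HCl, DMAP (0.2 equiv), CH2Cl2, 0 °C → rt
Reagents that add atoms: none
Why: Steglich (carbodiimide/DMAP) esterification of an unhindered aliphatic acid with the secondary alcohol 5 proceeds with retention at both carbinol centres, and low temperature with only catalytic DMAP should hold back E1cB loss of the aroate from the activated acyl species.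

Step 10
Reactants: 15 TBS-protected C–D–E diester
Product: 16 (R)-1-[3,5-bis(benzyloxy)phenyl]propan-2-yl (R)-3-({2,4-bis(benzyloxy)-6-[(R)-2-hydroxypropyl]benzoyl}oxy)butanoate (C–D–E alcohol)
Conditions: HF·pyridine, pyridine, THF, 0 °C → rt
Reagents that add atoms: none
Why: Fluoride-induced desilylation with pyridine-buffered HF is non-basic, so it should free the ring C carbinol without β-elimination in unit D, without touching the benzyl ethers, and without forming the alkoxide that would lactonise onto the neighbouring benzoate.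

Step 11
Reactants: 17 methyl (R)-3-hydroxybutanoate
Product: 18 methyl (R)-3-(tert-butyldimethylsilyloxy)butanoate
Conditions: TBSCl, imidazole, DMF, rt
Reagents that add atoms: tert-butyldimethylsilyl chloride, CC(C)(C)[Si](C)(C)Cl
Why: Silylation of the secondary alcohol (TBSCl/imidazole) masks the hydroxyl of unit B so that its acid can later be activated without self-condensation.

Step 12
Reactants: 18 methyl (R)-3-(tert-butyldimethylsilyloxy)butanoate
Product: 19 (R)-3-(tert-butyldimethylsilyloxy)butanoic acid
Conditions: LiOH·H2O, THF/MeOH/H2O, 0 °C → rt; 1 M HCl to pH 4, 0 °C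
Reagents that add atoms: lithium hydroxide, [Li+].[OH-]
Why: Saponification of the methyl ester with LiOH should give the acid because the β-silyloxy group is a poor leaving group for elimination, and careful acidification to pH 4 keeps the silyl ether.

Step 13
Reactants: 16 C–D–E alcohol; 19 (R)-3-(tert-butyldimethylsilyloxy)butanoic acid
Product: 20 TBS-protected B–C–D–E chain (16 acylated at the ring C carbinol by the (R)-3-(tert-butyldimethylsilyloxy)butanoyl group)
Conditions: EDC·HCl, DMAP (0.2 equiv), CH2Cl2, 0 °C → rt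
Reagents that add atoms: none
Why: Steglich esterification of the ring C carbinol with the β-silyloxy acid goes with retention at both centres, the alcohol being acylated faster than it can transesterify onto its neighbouring hindered benzoate.

Step 14
Reactants: 20 TBS-protected B–C–D–E chain
Product: 21 tetra-O-benzyl chain alcohol (B–C–D–E with the free (R)-carbinol of unit B)
Conditions: HF·pyridine, pyridine, THF, 0 °C → rt
Reagents that add atoms: none
Why: Desilylation with buffered HF·pyridine, as in step 10, should release the single aliphatic hydroxyl of the chain under conditions too mild for β-elimination in the two β-acyloxy ester units.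

Step 15
Reactants: 22 2,2,6-trimethyl-4H-1,3-dioxin-4-one
Product: 24 2,2-dimethyl-6-(2-oxopropyl)-4H-1,3-dioxin-4-one, via lithium dienolate 23 (not isolated)
Conditions: LiHMDS (2 equiv), 22 (2 equiv), THF, −78 °C; AcCl (1 equiv), −78 °C; aq. HCl
Reagents that add atoms: acetyl chloride, CC(=O)Cl
Why: C-acylation of a vinylogous ester enolate: deprotonation of the 6-methyl group gives the dienolate, which is acetylated at its terminal (γ) carbon, and a twofold excess of enolate over acetyl chloride covers deprotonation of the more acidic product.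

Step 16
Reactants: 24 2,2-dimethyl-6-(2-oxopropyl)-4H-1,3-dioxin-4-one
Product: 26 2,2-dimethyl-6-(2,4-dioxopentyl)-4H-1,3-dioxin-4-one, via dilithium dianion 25 (not isolated)
Conditions: LDA (3 equiv), THF, −78 °C; N-methoxy-N-methylacetamide, −78 → −20 °C; aq. HCl to pH 3
Reagents that add atoms: N-methoxy-N-methylacetamide, CC(=O)N(C)OC
Why: Claisen-type acylation of a 1,3-dicarbonyl dianion at its terminal, last-formed carbanion; the N-methoxy-N-methyl amide gives a chelated tetrahedral adduct that collapses to the β-diketone only on acidic work-up, which should prevent over-acylation.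

Step 17
Reactants: 21 tetra-O-benzyl chain alcohol; 26 2,2-dimethyl-6-(2,4-dioxopentyl)-4H-1,3-dioxin-4-one
Product: 30 tetra-O-benzyl hansforester A (benzyl ethers on rings C/E; ring A phenols free), via acylketene 27 (not isolated), via triketo ester 28 (not isolated), via aldol adduct 29 (not isolated)
Conditions: 26 (1.5 equiv), PhMe, 110 °C, 1–2 h; then CsOAc, i-PrOH/CH2Cl2, rt; then HCl (i-PrOH), 0 °C → rt
Reagents that add atoms: none
Why: Heating 26 causes a retro-[4+2] loss of acetone to acylketene 27, whose central ketene carbon is attacked by the one free hydroxyl of 21, so the ester C–O bond to the future C1 carboxyl forms while that carbon is still unhindered and gives triketo ester 28; caesium acetate then generates the carbanion at C2 (between the ester and the C3 ketone), which adds to the C7 methyl ketone to give aldol adduct 29, and acid dehydrates and enolises 29 to the arene. The closest known reaction type is the thermolysis of diketo-dioxinones in the presence of secondary alcohols followed by base/acid aldol aromatisation to resorcylate esters, a laboratory version of the polyketide orsellinate cyclisation. Ring A closes by a 6-exo-trig aldol addition (C2–C7 bond), formally 6-(enolexo) if the C2 anion is drawn as the ester enolate and 6-(enolendo) if drawn as the C3 ketone enolate, both favoured closures. No stereocentre is created in the product, because C7 and C2 of 29 become sp2 on aromatisation, and the four (R) centres of the chain are non-epimerisable carbinol carbons remote from the reacting sites. Chemoselectivity for the aliphatic hydroxyl is secured by the benzyl ethers on all four phenols of rings C and E, and of the two six-membered closures open to 28 (C2 onto the C7 ketone, or C6 onto the C1 ester) the aldol addition to the ketone is much the faster under weak base and is made irreversible by dehydration. Short heating limits lactonisation of 28 to a pyranone with loss of 21, and the weak acetate base is chosen so that the two β-acyloxy ester units do not undergo E1cB elimination.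

Step 18
Reactants: 30 tetra-O-benzyl hansforester A
Product: 31 hansforester A
Conditions: H2 (1 atm), 10 % Pd/C, EtOAc, rt
Reagents that add atoms: none
Why: Catalytic hydrogenolysis cleaves the four aryl benzyl ethers while the esters, the homobenzylic C–O bonds and the four stereocentres are inert to H2/Pd at room temperature.

**Compound list**

1 | 5-bromoresorcinol | Oc1cc(Br)cc(O)c1 | starting material
2 | 1,3-bis(benzyloxy)-5-bromobenzene | Brc1cc(OCc2ccccc2)cc(OCc2ccccc2)c1 | intermediate
3 | (R)-propylene oxide | C[C@@H]1CO1 | starting material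
4 | 3,5-bis(benzyloxy)phenylmagnesium bromide | Br[Mg]c1cc(OCc2ccccc2)cc(OCc2ccccc2)c1 | intermediate
5 | (R)-1-[3,5-bis(benzyloxy)phenyl]propan-2-ol | O[C@H](C)Cc1cc(OCc2ccccc2)cc(OCc2ccccc2)c1 | intermediate
6 | (R)-{[1-(3,5-bis(benzyloxy)phenyl)propan-2-yl]oxy}(tert-butyl)dimethylsilane | CC(C)(C)[Si](C)(C)O[C@H](C)Cc1cc(OCc2ccccc2)cc(OCc2ccccc2)c1 | intermediate
7 | (R)-{[1-(3,5-bis(benzyloxy)-2-bromophenyl)propan-2-yl]oxy}(tert-butyl)dimethylsilane | CC(C)(C)[Si](C)(C)O[C@H](C)Cc1cc(OCc2ccccc2)cc(OCc2ccccc2)c1Br | intermediate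
8 | aryllithium from 7 (Li in place of Br) | CC(C)(C)[Si](C)(C)O[C@H](C)Cc1cc(OCc2ccccc2)cc(OCc2ccccc2)c1[Li] | intermediate
9 | 2,4-bis(benzyloxy)-6-[(R)-2-(tert-butyldimethylsilyloxy)propyl]benzoic acid | CC(C)(C)[Si](C)(C)O[C@H](C)Cc1cc(OCc2ccccc2)cc(OCc2ccccc2)c1C(=O)O | intermediate
10 | (S)-pent-4-en-2-ol | C[C@H](O)CC=C | starting material
11 | (R)-pent-4-en-2-yl 2,4-bis(benzyloxy)-6-[(R)-2-(tert-butyldimethylsilyloxy)propyl]benzoate | CC(C)(C)[Si](C)(C)O[C@H](C)Cc1cc(OCc2ccccc2)cc(OCc2ccccc2)c1C(=O)O[C@H](C)CC=C | intermediate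
12 | ozonide (1,2,4-trioxolane) of 11, mixture of epimers at the trioxolane carbon | CC(C)(C)[Si](C)(C)O[C@H](C)Cc1cc(OCc2ccccc2)cc(OCc2ccccc2)c1C(=O)O[C@H](C)CC1OCOO1 | intermediate
13 | (R)-4-oxobutan-2-yl 2,4-bis(benzyloxy)-6-[(R)-2-(tert-butyldimethylsilyloxy)propyl]benzoate | CC(C)(C)[Si](C)(C)O[C@H](C)Cc1cc(OCc2ccccc2)cc(OCc2ccccc2)c1C(=O)O[C@H](C)CC=O | intermediate
14 | (R)-3-({2,4-bis(benzyloxy)-6-[(R)-2-(tert-butyldimethylsilyloxy)propyl]benzoyl}oxy)butanoic acid | CC(C)(C)[Si](C)(C)O[C@H](C)Cc1cc(OCc2ccccc2)cc(OCc2ccccc2)c1C(=O)O[C@H](C)CC(=O)O | intermediate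
15 | TBS-protected C–D–E diester | CC(C)(C)[Si](C)(C)O[C@H](C)Cc1cc(OCc2ccccc2)cc(OCc2ccccc2)c1C(=O)O[C@H](C)CC(=O)O[C@H](C)Cc1cc(OCc2ccccc2)cc(OCc2ccccc2)c1 | intermediate
16 | C–D–E alcohol | O[C@H](C)Cc1cc(OCc2ccccc2)cc(OCc2ccccc2)c1C(=O)O[C@H](C)CC(=O)O[C@H](C)Cc1cc(OCc2ccccc2)cc(OCc2ccccc2)c1 | intermediate
17 | methyl (R)-3-hydroxybutanoate | O[C@H](C)CC(=O)OC | starting material
18 | methyl (R)-3-(tert-butyldimethylsilyloxy)butanoate | CC(C)(C)[Si](C)(C)O[C@H](C)CC(=O)OC | intermediate
19 | (R)-3-(tert-butyldimethylsilyloxy)butanoic acid | CC(C)(C)[Si](C)(C)O[C@H](C)CC(=O)O | intermediate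
20 | TBS-protected B–C–D–E chain | CC(C)(C)[Si](C)(C)O[C@H](C)CC(=O)O[C@H](C)Cc1cc(OCc2ccccc2)cc(OCc2ccccc2)c1C(=O)O[C@H](C)CC(=O)O[C@H](C)Cc1cc(OCc2ccccc2)cc(OCc2ccccc2)c1 | intermediate
21 | tetra-O-benzyl chain alcohol | O[C@H](C)CC(=O)O[C@H](C)Cc1cc(OCc2ccccc2)cc(OCc2ccccc2)c1C(=O)O[C@H](C)CC(=O)O[C@H](C)Cc1cc(OCc2ccccc2)cc(OCc2ccccc2)c1 | intermediate
22 | 2,2,6-trimethyl-4H-1,3-dioxin-4-one | CC1=CC(=O)OC(C)(C)O1 | starting material
23 | lithium dienolate of 22 | C=C1C=C(O[Li])OC(C)(C)O1 | intermediate
24 | 2,2-dimethyl-6-(2-oxopropyl)-4H-1,3-dioxin-4-one | CC(=O)CC1=CC(=O)OC(C)(C)O1 | intermediate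
25 | dilithium dianion of 24 | C=C(O[Li])C=C1C=C(O[Li])OC(C)(C)O1 | intermediate
26 | 2,2-dimethyl-6-(2,4-dioxopentyl)-4H-1,3-dioxin-4-one | CC(=O)CC(=O)CC1=CC(=O)OC(C)(C)O1 | intermediate
27 | acylketene 3,5,7-trioxooct-1-en-1-one | CC(=O)CC(=O)CC(=O)C=C=O | intermediate
28 | 3,5,7-trioxooctanoate of 21 (triketo ester) | CC(=O)CC(=O)CC(=O)CC(=O)O[C@H](C)CC(=O)O[C@H](C)Cc1cc(OCc2ccccc2)cc(OCc2ccccc2)c1C(=O)O[C@H](C)CC(=O)O[C@H](C)Cc1cc(OCc2ccccc2)cc(OCc2ccccc2)c1 | intermediate
29 | aldol adduct: 2-hydroxy-2-methyl-4,6-dioxocyclohexane-1-carboxylate of 21, mixture of diastereomers and enol forms | CC1(O)CC(=O)CC(=O)C1C(=O)O[C@H](C)CC(=O)O[C@H](C)Cc1cc(OCc2ccccc2)cc(OCc2ccccc2)c1C(=O)O[C@H](C)CC(=O)O[C@H](C)Cc1cc(OCc2ccccc2)cc(OCc2ccccc2)c1 | intermediate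
30 | tetra-O-benzyl hansforester A (rings C and E benzylated) | Cc1cc(O)cc(O)c1C(=O)O[C@H](C)CC(=O)O[C@H](C)Cc1cc(OCc2ccccc2)cc(OCc2ccccc2)c1C(=O)O[C@H](C)CC(=O)O[C@H](C)Cc1cc(OCc2ccccc2)cc(OCc2ccccc2)c1 | intermediate
31 | hansforester A | Cc1cc(O)cc(O)c1C(=O)O[C@H](C)CC(=O)O[C@H](C)Cc1cc(O)cc(O)c1C(=O)O[C@H](C)CC(=O)O[C@H](C)Cc1cc(O)cc(O)c1 | target

**Step count**
Total: 18 steps. Longest linear sequence: 14 steps (1–10, 13, 14, 17, 18) from 5-bromoresorcinol.

**Steps most likely to fail**

1. Step 17. On heating, the triketo ester may lactonise to a pyranone and expel the chain alcohol, the acylketene may be consumed by self-condensation, and the base may start β-elimination in units B and D. The fallback sets out from 16 and returns at 31; it brings ring A in as a preformed, benzyl-protected orsellinate. Commercial methyl orsellinate is benzylated (BnBr, K2CO3, DMF) to methyl 2,4-bis(benzyloxy)-6-methylbenzoate F1 and saponified (KOH, DMSO/H2O, 90 °C) to 2,4-bis(benzyloxy)-6-methylbenzoic acid F2. Mitsunobu esterification of F2 with 10 (PPh3, DIAD) gives, with inversion, (R)-pent-4-en-2-yl 2,4-bis(benzyloxy)-6-methylbenzoate F3. Ozonolysis through the ozonide F4 and PPh3 reduction give (R)-4-oxobutan-2-yl 2,4-bis(benzyloxy)-6-methylbenzoate F5, and Pinnick oxidation gives (R)-3-{[2,4-bis(benzyloxy)-6-methylbenzoyl]oxy}butanoic acid F6. EDC/DMAP coupling of F6 with alcohol 16 gives hexa-O-benzyl hansforester A F7, and hydrogenolysis (H2, Pd/C) of F7 gives 31.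

2. Step 9. Activation of the β-aroyloxy acid may lead to E1cB loss of the aroate, giving a crotonate ester and returning acid 9. The fallback sets out from 14 and returns at 15; the acid is used as the nucleophile instead of being activated. The enantiomeric alcohol (S)-1-[3,5-bis(benzyloxy)phenyl]propan-2-ol F8 is made as in step 2 from Grignard reagent 4 and (S)-propylene oxide. Mitsunobu coupling of F8 with 14 (PPh3, DIAD, THF) inverts the carbinol carbon and gives 15 directly.

3. Step 7. Ozone may over-oxidise the benzyloxy-substituted arene or the benzylic positions, and the aroate may be lost by β-elimination from the aldehyde during work-up. The fallback sets out from 9 and returns at 14; the C4 unit is introduced at the acid oxidation level. Allyl (S)-3-hydroxybutanoate F9 is made from ethyl (S)-3-hydroxybutanoate by Ti(OiPr)4-catalysed transesterification with allyl alcohol. Mitsunobu esterification of 9 with F9 gives, with inversion, allyl (R)-3-({2,4-bis(benzyloxy)-6-[(R)-2-(tert-butyldimethylsilyloxy)propyl]benzoyl}oxy)butanoate F10. Pd(PPh3)4 with N-methylaniline as allyl acceptor then gives 14.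

**Further compounds**

F1 | step 17 | methyl 2,4-bis(benzyloxy)-6-methylbenzoate | Cc1cc(OCc2ccccc2)cc(OCc2ccccc2)c1C(=O)OC
F2 | step 17 | 2,4-bis(benzyloxy)-6-methylbenzoic acid | Cc1cc(OCc2ccccc2)cc(OCc2ccccc2)c1C(=O)O
F3 | step 17 | (R)-pent-4-en-2-yl 2,4-bis(benzyloxy)-6-methylbenzoate | Cc1cc(OCc2ccccc2)cc(OCc2ccccc2)c1C(=O)O[C@H](C)CC=C
F4 | step 17 | ozonide (1,2,4-trioxolane) of F3 | Cc1cc(OCc2ccccc2)cc(OCc2ccccc2)c1C(=O)O[C@H](C)CC1OCOO1
F5 | step 17 | (R)-4-oxobutan-2-yl 2,4-bis(benzyloxy)-6-methylbenzoate | Cc1cc(OCc2ccccc2)cc(OCc2ccccc2)c1C(=O)O[C@H](C)CC=O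
F6 | step 17 | (R)-3-{[2,4-bis(benzyloxy)-6-methylbenzoyl]oxy}butanoic acid | Cc1cc(OCc2ccccc2)cc(OCc2ccccc2)c1C(=O)O[C@H](C)CC(=O)O
F7 | step 17 | hexa-O-benzyl hansforester A | Cc1cc(OCc2ccccc2)cc(OCc2ccccc2)c1C(=O)O[C@H](C)CC(=O)O[C@H](C)Cc1cc(OCc2ccccc2)cc(OCc2ccccc2)c1C(=O)O[C@H](C)CC(=O)O[C@H](C)Cc1cc(OCc2ccccc2)cc(OCc2ccccc2)c1
F8 | step 9 | (S)-1-[3,5-bis(benzyloxy)phenyl]propan-2-ol | C[C@H](O)Cc1cc(OCc2ccccc2)cc(OCc2ccccc2)c1
F9 | step 7 | allyl (S)-3-hydroxybutanoate | C[C@H](O)CC(=O)OCC=C
F10 | step 7 | allyl (R)-3-({2,4-bis(benzyloxy)-6-[(R)-2-(tert-butyldimethylsilyloxy)propyl]benzoyl}oxy)butanoate | CC(C)(C)[Si](C)(C)O[C@H](C)Cc1cc(OCc2ccccc2)cc(OCc2ccccc2)c1C(=O)O[C@H](C)CC(=O)OCC=C
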